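The data were computed from invented constants; scatter was added.

The south-west run got more partner than the east run (0.30 M against 0.20 M), and it stands higher in left-handed product, 59.1% against 42.9% at their last readings. The asked flask is the east run itself, so far followed to 6.00 d.

| flask | left-handed substrate | right-handed substrate | partner | remark | time |
|---|---|---|---|---|---|
| east | 0.10 M | 0.10 M | 0.20 M (in portions, 3) | the very flask that is asked about, followed so far; portions every 4.0 h |  |
| south-west | 0.10 M | 0.10 M | 0.30 M (in portions, 3) | run made earlier; portions every 4.0 h |  |
| flask | 0.10 M | 0.10 M | 0.200 M (in portions, 3) | the portions of partner follow each other after 4.0 h, the first at the start | 15 d |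

- east (time / d: left-handed substrate / %, left-handed product / %, right-handed substrate / %): 1.25: 32.7, 33.0, 32.4; 2.50: 29.1, 40.7, 29.0; 4.00: 28.6, 42.9, 28.6; 5.00: 27.1, 43.4, 27.4; 6.00: 28.0, 42.9, 28.1
- south-west (time / d: left-handed substrate / %, left-handed product / %, right-handed substrate / %): 1.25: 26.7, 47.6, 25.7; 4.00: 19.6, 59.3, 19.4; 8.00: 19.4, 57.7, 19.9; 10.0: 19.5, 59.4, 19.5; 15.0: 19.1, 59.1, 20.1

(scatter of a reading: 0.5 percentage points)

1. the state of affairs at 15 d: stopped, and by what, or still going (the partner has run out first / forward and back rates have come level / all of the left-handed substrate has reacted / it is still moving)
2. how much of the left-handed substrate and right-handed substrate together has reacted by 15 d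
3. how much left-handed product there is at 15 d, in percent of the left-handed substrate and right-handed substrate together charged
4. how much right-handed substrate there is at 15 d, in percent of the left-handed substrate and right-handed substrate together charged

- partner is single-handed; left-handed substrate and right-handed substrate are mirror images of each other, charged as a racemate, each of them at the stated concentration
- the reaction counts as stopped when no species that holds the left-handed substrate and right-handed substrate together changes by six tenths of a point or more over the second half of the time
- what has gone into achiral form counts as reacted
- the handed part of partner does not stay in what it makes, so the products of the two hands are mirror images too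

Ines holds that the plateau is a balance of forward and back rates: the east readings lie flat from 4.00 d, substrate and product stand side by side, and more partner shifted the level. Tom holds that the flask stopped on the partner, the limiting reagent.

He takes the symmetric case as zero. The products of the two hands are mirror images, so a balance means equal amounts of them. But the east readings from 4.00 d average 55.9% of the two substrates together and 43.1% of left-handed product, which leaves 1 percentage point for everything else. Ines keeps one region: the two substrates do sit at that zero, 28.0% and 28.1% at the last east reading.

My own reckoning follows Tom. Let t be the fraction of the substrate pair left and β the partner charged per pair charged, 1.00 in east. Suppose partner reacts at a rate proportional to t and is also lost on its own. Once no partner remains, β = (1 − t) + κ ln(1/t), where κ, the loss number, is the t at which partner splits evenly between product and loss.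

South-west, with β = 1.50 and a mean t of 39.1% from 4.00 d, gives a κ read from those scattered readings of 0.950. The east t then asks for 0.992 partner per pair, close to the 1.00 charged. So I commit to a stopped flask with 44.1% reacted.

The forecast says the partner has run out first, with 44% reacted, 43.1% left-handed product and 28% right-handed substrate: "Substrate remains, so the partner ran out first."

The simulation gives the partner has run out first, with 44.4% reacted, 43.0% left-handed product and 27.8% right-handed substrate; 0% of the partner remains against 56% of the left-handed substrate.

    left-handed substrate ⇌ achiral form (K = 0.0241, k = 2.80 /h)
    partner + right-handed substrate → right-handed product (k = 0.00506 /M/h)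
    partner → decomposition product (k = 1.51 × 10⁻⁴ /h)
    partner → decomposed reagent (k = 0.0305 /h)
    right-handed substrate ⇌ achiral form (K = 0.0241, k = 2.80 /h)
    partner + left-handed substrate → left-handed product (k = 0.313 /M/h)

This flask's simulated end, t = 55.6%, asks for 1.00 partner per pair against 1.00 charged. The neighbour flask changes one setting, 0.50 M of partner, which is 2.50 per pair. Its substrates end at 8.97% and 8.97%, so t = 17.9%, and the rule asks for 2.46 per pair against the 2.50 charged. That neighbour flask keeps 0% of its partner and reaches 80.5% of left-handed product.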